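The constants of the flask north are unknown to me, so instead of a rate law I look for one number into which the charges and the readings fold.

common to all: J 10 mM

| run | Q | G | temperature | remark | time |
|---|---|---|---|---|---|
| north | 0.70 equiv | 0.25 equiv | 100 °C | the very flask that is asked about, followed so far |  |
| east | 0.70 equiv | 0.25 equiv | 85 °C | run made earlier |  |
| flask | 0.700 equiv | 0.250 equiv | 100 °C |  | 6.0 h |

| run | time / h | X / % |
|---|---|---|
| north | 0.667 | 12.0 |
| north | 1.33 | 15.0 |
| north | 2.00 | 16.0 |
| north | 3.00 | 16.2 |
| north | 4.00 | 16.8 |
| north | 5.00 | 17.2 |
| east | 1.33 | 10.0 |
| east | 3.00 | 18.3 |
| east | 4.00 | 18.2 |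
| east | 6.00 | 20.3 |
| east | 8.00 | 20.4 |
| east | 10.0 | 21.8 |

(standard deviation of a reading: 0.5 percentage points)

- noon: at 6.0 h raise the temperature by 25 K, then wait 2.0 h
- winter: at 6.0 h add Q, 50.0% of the amount charged, then wait 2.0 h
- midnight: change nothing and wait 2.0 h more
- spring: at 6.0 h take out 90% of the X then present, then wait 2.0 h

- X taken out counts as made
- additions bring no volume worth counting

1. X, in percent of the J and G together first charged, at 6.0 h
2. the remedy with the largest gain of X, or "none" below 2 percentage points (noon / winter / midnight / spring / none)
3. X present, with what was taken out counted in, in percent of the J and G together first charged, after noon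
4. X present, with what was taken out counted in, in percent of the J and G together first charged, after winter

In the north run the last 3 readings rise by 1 percentage point against a scatter of 0.5 points on each, so I read them as a level and take their mean, 16.7%. The gap between X and that level closes with a time constant of about 0.660 h, as read from the first two readings. If one Q makes one X, the charge of Q allows 56.0%, and the level lies far below that, so I suppose that Q is the limiting reagent and that something else takes most of it. I therefore follow where the charged Q ends and fold the flask into one ratio:

capture share = X level × (J and G charged, per J) / (Q charged, per J) = 29.9%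

This capture share, the fraction of the charged Q that ends as X, is the number I carry. The asked time is 9.09 time constants, so I put X at the level, 16.7%. Noon, midnight and spring bring no new Q, so I reckon them at that level too, while winter's dose earns the same share:

X after winter = capture share × Q with the dose / (J and G charged) = 25.1%

Winter stands 8.4 points above the level, so winter is my choice. The share does not carry over to the east run, made at 85 °C with the same charges, though: its last 3 readings give a share of 37.2%, which is higher, so mine belongs to 100 °C.

The forecast differs from my reckoning in its numbers, with X higher at 17.6%, 18.5% after noon and a lower 22% after winter, but it also picks winter: “winter is the most robust remedy”.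

The flask gives 17.0%, 17.0% after noon and 24.0% after winter, so the choice is winter.

    J ⇌ G (K = 0.540, k = 4.90 × 10⁻⁴ /min, Ea = 118 kJ/mol, ΔH = −42.0 kJ/mol)
    J + Q → X (k = 1.00 /M/min, Ea = 63.0 kJ/mol)
    Q + G → D (k = 7.10 /M/min, Ea = 59.0 kJ/mol)
    Q → Z (k = 0.0110 /min, Ea = 103 kJ/mol)
    (constants at 100 °C)

X stands still in this flask because the level of Q, the limiting reagent, falls: 0.00964% of the charge is free at 6.00 h, and the run with that level held reaches 70.1% against 17.0%. The capture share gave winter 1.1 points too much, which is less than winter's gain of 7 points. On the neighbour charged with 1.20 equiv of Q the share gives 28.7%, and that flask holds 30.7%.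

The numbers in the tables are calculated with made-up constants; noise was put on by code.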